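**Assumptions**
- Irigenin has no stereocentres, so it is achiral and no enantioselective step is needed. The only stereocentre in the route (in 16) is racemic and is destroyed in Step 9.
- 3-Hydroxy-4,5-dimethoxybenzaldehyde (11) is taken as commercially available.

## Retrosynthetic overview
1. Irigenin comes from global hydrogenolysis of the tri-O-benzyl isoflavone 17, so the 5-, 7- and 3'-OH groups are carried as OBn and the three OMe groups are installed as such.
2. Key bold step: the isoflavone is made by oxidative 1,2-aryl migration of a 2'-hydroxychalcone (hypervalent iodine, MeOH/HC(OMe)3) to an aryl-shifted dimethyl acetal, then acid cyclisation. This replaces the usual Suzuki coupling of a 3-iodochromone and the deoxybenzoin/one-carbon cyclisation.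
3. The chalcone comes from Claisen–Schmidt condensation of the A-ring acetophenone 10 and the B-ring aldehyde 12.
4. Ring A is built from methyl gallate by 4-O-methylation, bis-benzylation, DIBAL reduction, Dakin-type Baeyer–Villiger oxidation and Friedel–Crafts acetylation. Ring B is a one-step benzylation.
5. Ring order: arene A and arene B are pre-formed, the enone is formed by aldol condensation, and the pyranone ring C is closed last.

## Route

**Step 1**
Reactants: 1 methyl gallate (methyl 3,4,5-trihydroxybenzoate); 2 iodomethane
Product: 3 methyl 3,5-dihydroxy-4-methoxybenzoate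
Conditions: MeI (1.0 equiv), NaHCO3, DMF, 50 °C
Reagents that add atoms: iodomethane, CI
Why: The 4-OH, para to the ester, is the most acidic phenol, so a weak base and one equivalent of electrophile give selective 4-O-methylation (Williamson ether synthesis).

**Step 2**
Reactants: 3; 4 benzyl bromide
Product: 5 methyl 3,5-bis(benzyloxy)-4-methoxybenzoate
Conditions: BnBr (2.4 equiv), K2CO3, DMF, 60 °C
Reagents that add atoms: benzyl bromide, BrCc1ccccc1
Why: Williamson O-benzylation of both remaining phenols; these benzyl groups become the 5-OBn and 7-OBn of the isoflavone.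

**Step 3**
Reactants: 5
Product: 6 3,5-bis(benzyloxy)-4-methoxybenzaldehyde
Conditions: DIBAL-H (1.1 equiv), toluene/CH2Cl2, −78 °C, then Rochelle salt work-up
Reagents that add atoms: none
Why: Low-temperature DIBAL reduction stops at the aldehyde stage because of the stable tetrahedral aluminium hemiacetal; the benzyl and methyl ethers are untouched.

**Step 4**
Reactants: 6; 7 mCPBA
Product: 8 3,5-bis(benzyloxy)-4-methoxyphenol
Conditions: (i) mCPBA, CH2Cl2, 0 °C to rt; (ii) K2CO3, MeOH, rt (aryl formate hydrolysed in the same pot)
Reagents that add atoms: mCPBA, OOC(=O)c1cccc(Cl)c1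
Why: Dakin-type Baeyer–Villiger oxidation; the electron-rich aryl group migrates preferentially over H, as in the standard conversion of 3,4,5-trimethoxybenzaldehyde to 3,4,5-trimethoxyphenol.

**Step 5**
Reactants: 8; 9 acetic acid
Product: 10 1-[4,6-bis(benzyloxy)-2-hydroxy-5-methoxyphenyl]ethan-1-one
Conditions: AcOH, BF3·OEt2 (3 equiv), 60 °C, 3 h
Reagents that add atoms: acetic acid, CC(=O)O
Why: BF3-mediated Friedel–Crafts (Nencki-type) ortho-acetylation of the phenol. The two free ring positions are equivalent and the para position is blocked by OMe, so only one regioisomer forms, with the chelated 2'-OH ready for chromone formation.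

**Step 6**
Reactants: 11 3-hydroxy-4,5-dimethoxybenzaldehyde; 4 benzyl bromide
Product: 12 3-(benzyloxy)-4,5-dimethoxybenzaldehyde
Conditions: BnBr, K2CO3, acetone, reflux
Reagents that add atoms: benzyl bromide, BrCc1ccccc1
Why: Williamson benzylation masks the future 3'-OH, which would otherwise be oxidised by the iodane in Step 8.

**Step 7**
Reactants: 10; 12
Product: 13 (E)-1-[4,6-bis(benzyloxy)-2-hydroxy-5-methoxyphenyl]-3-(3-benzyloxy-4,5-dimethoxyphenyl)prop-2-en-1-one
Conditions: 50% aq. KOH, EtOH, rt, 48 h
Reagents that add atoms: none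
Why: Claisen–Schmidt aldol condensation; the E-enone is thermodynamically favoured and the chelated 2'-OH remains free.

**Step 8**
Reactants: 13; 14 methanol; 15 trimethyl orthoformate
Product: 16 1-[4,6-bis(benzyloxy)-2-hydroxy-5-methoxyphenyl]-2-(3-benzyloxy-4,5-dimethoxyphenyl)-3,3-dimethoxypropan-1-one (racemic)
Conditions: PhI(OAc)2 (1.5 equiv), HC(OMe)3, MeOH, conc. H2SO4 (cat.), rt
Reagents that add atoms: methanol, CO; trimethyl orthoformate, COC(OC)OC
Why: Oxidative rearrangement of the chalcone. The ArI(III) species adds across the enone alkene with methoxide at the benzylic carbon. The electron-rich 3,4,5-trialkoxyaryl ring then migrates 1,2 through a phenonium intermediate, displacing PhI. The resulting oxocarbenium is trapped as the dimethyl acetal. The new CH stereocentre is racemic and is destroyed in Step 9.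
Proposed new method: not strictly new; it is the hypervalent-iodine variant of the classical Tl(III) chalcone-to-isoflavone rearrangement, applied here to a heavily benzyloxylated substrate.

**Step 9**
Reactants: 16
Product: 17 5,7,3'-tris(benzyloxy)-6,4',5'-trimethoxyisoflavone (3-[3-(benzyloxy)-4,5-dimethoxyphenyl]-5,7-bis(benzyloxy)-6-methoxy-4H-chromen-4-one)
Conditions: 2 M HCl, MeOH, 60 °C, 1 h
Reagents that add atoms: none
Why: The phenol attacks the acetal-derived oxocarbenium, and loss of two MeOH gives the chromone C2=C3 bond (acid-catalysed cyclodehydration).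

**Step 10**
Reactants: 17
Product: 18 irigenin
Conditions: H2 (1 atm), 10% Pd/C, THF/MeOH 1:1, rt
Reagents that add atoms: none (H2 adds only hydrogen)
Why: Pd-catalysed hydrogenolysis removes the three aryl benzyl ethers. Aryl methyl ethers and the chromone C2=C3 survive at 1 atm. No stereocentres are involved.

## Compound list
1 | methyl gallate | COC(=O)c1cc(O)c(O)c(O)c1 | starting material
2 | iodomethane | CI | reagent
3 | methyl 3,5-dihydroxy-4-methoxybenzoate | COC(=O)c1cc(O)c(OC)c(O)c1 | intermediate
4 | benzyl bromide | BrCc1ccccc1 | reagent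
5 | methyl 3,5-bis(benzyloxy)-4-methoxybenzoate | COC(=O)c1cc(OCc2ccccc2)c(OC)c(OCc2ccccc2)c1 | intermediate
6 | 3,5-bis(benzyloxy)-4-methoxybenzaldehyde | COc1c(OCc2ccccc2)cc(C=O)cc1OCc1ccccc1 | intermediate
7 | mCPBA | OOC(=O)c1cccc(Cl)c1 | reagent
8 | 3,5-bis(benzyloxy)-4-methoxyphenol | COc1c(OCc2ccccc2)cc(O)cc1OCc1ccccc1 | intermediate
9 | acetic acid | CC(=O)O | reagent
10 | 1-[4,6-bis(benzyloxy)-2-hydroxy-5-methoxyphenyl]ethanone | CC(=O)c1c(O)cc(OCc2ccccc2)c(OC)c1OCc1ccccc1 | intermediate
11 | 3-hydroxy-4,5-dimethoxybenzaldehyde | COc1cc(C=O)cc(O)c1OC | starting material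
12 | 3-(benzyloxy)-4,5-dimethoxybenzaldehyde | COc1cc(C=O)cc(OCc2ccccc2)c1OC | intermediate
13 | 2'-hydroxychalcone (E) | COc1cc(/C=C/C(=O)c2c(O)cc(OCc3ccccc3)c(OC)c2OCc2ccccc2)cc(OCc2ccccc2)c1OC | intermediate
14 | methanol | CO | reagent
15 | trimethyl orthoformate | COC(OC)OC | reagent
16 | aryl-shifted dimethyl acetal (racemic) | COC(OC)C(c1cc(OC)c(OC)c(OCc2ccccc2)c1)C(=O)c1c(O)cc(OCc2ccccc2)c(OC)c1OCc1ccccc1 | intermediate
17 | tri-O-benzyl irigenin | COc1cc(-c2coc3cc(OCc4ccccc4)c(OC)c(OCc4ccccc4)c3c2=O)cc(OCc2ccccc2)c1OC | intermediate
18 | irigenin (achiral) | COc1cc(-c2coc3cc(O)c(OC)c(O)c3c2=O)cc(O)c1OC | target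

## Summary
Total steps: 10. Longest linear sequence: 9 (Steps 1, 2, 3, 4, 5, 7, 8, 9, 10; Step 6 is a parallel branch).

**Three steps most likely to fail**
1. **Step 8 (oxidative aryl migration).** Over-oxidation of the electron-rich arenes, or competing flavone or aurone formation, could lower the yield.
   - Fallback: switch to the deoxybenzoin route, converging at 17. Acylate phenol 8 with (3-benzyloxy-4,5-dimethoxyphenyl)acetic acid (BF3·OEt2), then close the ring with DMF/MsCl/BF3·OEt2.
2. **Step 5 (BF3/AcOH acetylation).** Partial debenzylation or poor conversion on the bis-benzyloxy phenol is possible.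
   - Fallback: ortho-formylate 8 (MgCl2, Et3N, paraformaldehyde), add MeMgBr, then oxidise the secondary alcohol (MnO2 or IBX) to give 10.
3. **Step 10 (hydrogenolysis).** Over-reduction of C2=C3 to the isoflavanone is the concern.
   - Fallback: use non-reductive debenzylation, TFA with pentamethylbenzene in CH2Cl2 at 0 °C, which leaves the aryl methyl ethers and the enone intact.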